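**Retrosynthetic overview**

1. Endgame: target ← aryl acetate ← allyl-to-prenyl cross-metathesis ← Pd/formate opening of a temporary oxane (ring C) that ties the first side-chain carbon on C7 (C7a) to the C2 oxygen (O2) ← C3 aroylation.
2. Key disconnection: C1–C9 and C5–C6 are cut together, leading back to a monocyclic oxane that carries a dioxinone (masked acylketene: C9 on C5, with C4) and an axial CH2I arm (C6).
3. Enabling feature: the bridging ketone C9 is flanked by C1 and C5, which are also the α-carbons of the C2–C3–C4 β-diketone. Ring A (C1-C2-C3-C4-C5-C9) is therefore a cyclised 3,5-dioxo acid (dearomatised acylphloroglucinol), and the endo C7 side chain lies over O2 of ring A, so it can be tied there.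
4. Precursors: the oxane lactone comes from 3,3-dimethylglutaric anhydride (an auxiliary-controlled anti-aldol sets C7); the lavandulyl dioxinone comes from (R)-lavandulol by Negishi coupling.
5. Ring order: ring C (temporary, step 6) → ring A, then ring B (C1-C9-C5-C6-C7-C8), both in step 14 → ring C opened (step 16).

Key step: step 14

Remark: C1–C9 are the bicyclo[3.3.1]nonane carbons of the target (C1 = bridgehead with prenyl, C5 = bridgehead with the lavandulyl group, C9 = bridging ketone); C7a is the first carbon of the C7 side chain.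
Remark: (R)-lavandulol is taken as purchasable in enantiopure form (otherwise lipase resolution of the racemate); it gives the (S) side-chain centre of the target because the CIP ranking changes.
Remark: the magnesium-mediated anti-aldol of step 3 is assumed to add to the chelated-enolate face used in Evans alkylations; if the opposite sense is found, the (R)-auxiliary is used.
Remark: the C1 epimers of 14 and both alkene isomers of 23 and 24 converge in step 14.

**Step 1**
Reactants: 1 3,3-dimethylglutaric anhydride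
Product: 2 5-tert-butoxy-3,3-dimethyl-5-oxopentanoic acid
Conditions: t-BuOH, DMAP (cat.), Et3N, PhMe, 110 °C
Reagents that add atoms: tert-butanol, CC(C)(C)O
Why: Alcoholysis of the symmetrical cyclic anhydride should give the mono-ester, and the tert-butyl ester survives LiBH4 and the later enolate steps.

**Step 2**
Reactants: 2 5-tert-butoxy-3,3-dimethyl-5-oxopentanoic acid; 3 (S)-4-benzyl-2-oxazolidinone
Product: 5 tert-butyl 5-[(S)-4-benzyl-2-oxooxazolidin-3-yl]-3,3-dimethyl-5-oxopentanoate, via mixed pivalic anhydride 4 (not isolated)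
Conditions: PivCl, Et3N, THF, −20 °C; then 3, LiCl, 23 °C
Reagents that add atoms: pivaloyl chloride, CC(C)(C)C(Cl)=O (kept only in intermediate 4)
Why: N-Acylation of the Evans auxiliary through the mixed anhydride is routine for hindered acids.

**Step 3**
Reactants: 5 the imide; 6 acrolein
Product: 8 tert-butyl (4R,5R)-4-[(S)-4-benzyl-2-oxooxazolidine-3-carbonyl]-5-hydroxy-3,3-dimethylhept-6-enoate, via silyl aldol ether 7 (not isolated)
Conditions: MgCl2 (10 mol %), Et3N, TMSCl, EtOAc, 23 °C; then TFA (cat.), MeOH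
Reagents that add atoms: chlorotrimethylsilane, C[Si](C)(C)Cl (kept only in intermediate 7)
Why: In the magnesium-halide-catalysed anti-selective Evans aldol the chelated Z-enolate should be attacked opposite the benzyl group, which sets C7 as in the target, and the boat-like transition state gives the anti carbinol C7a, the relative configuration that later puts CH2OTs and vinyl cis on ring C.

**Step 4**
Reactants: 8 the anti-aldol adduct
Product: 9 tert-butyl (4S,5R)-5-hydroxy-4-(hydroxymethyl)-3,3-dimethylhept-6-enoate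
Conditions: LiBH4, MeOH (1 equiv), THF, 0 °C
Reagents that add atoms: none
Why: Reductive removal of the auxiliary should leave the tert-butyl ester, the vinyl group and both stereocentres untouched.

**Step 5**
Reactants: 9 the diol
Product: 10 tert-butyl (4S,5R)-5-hydroxy-3,3-dimethyl-4-(tosyloxymethyl)hept-6-enoate
Conditions: TsCl, pyridine, CH2Cl2, 0 °C
Reagents that add atoms: p-toluenesulfonyl chloride, Cc1ccc(cc1)S(Cl)(=O)=O
Why: Sulfonylation should select the primary over the secondary allylic hydroxyl.

**Step 6**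
Reactants: 10 the hydroxy tosylate
Product: 11 (5S,6R)-4,4-dimethyl-5-(tosyloxymethyl)-6-vinyltetrahydro-2H-pyran-2-one
Conditions: TFA, CH2Cl2, 0 → 23 °C; then PhMe, 60 °C
Reagents that add atoms: none
Why: Acidolysis of the tert-butyl ester and δ-lactonisation by the secondary hydroxyl (retention at C7a) should form ring C with CH2OTs and vinyl cis.

**Step 7**
Reactants: 11 the lactone; 12 prenyl bromide
Product: 14 (5S,6R)-4,4-dimethyl-3-prenyl-5-(tosyloxymethyl)-6-vinyltetrahydro-2H-pyran-2-one, via lithium enolate 13 (not isolated)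
Conditions: LDA (lithium diisopropylamide), THF, −78 °C; then 12, DMPU, −78 → −40 °C
Reagents that add atoms: none
Why: Lactone enolate alkylation with a reactive allylic bromide installs the C1 prenyl group; the C1 configuration is irrelevant because C1 becomes trigonal in step 14.

**Step 8**
Reactants: 15 (R)-lavandulol
Product: 16 (R)-lavandulyl iodide
Conditions: I2, PPh3, imidazole, CH2Cl2, 0 °C
Reagents that add atoms: iodine, II
Why: Appel-type iodination of the primary alcohol does not touch the stereocentre.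

**Step 9**
Reactants: 17 2,2,6-trimethyl-4H-1,3-dioxin-4-one
Product: 18 5-iodo-2,2,6-trimethyl-4H-1,3-dioxin-4-one
Conditions: NIS, AcOH, 23 °C
Reagents that add atoms: N-iodosuccinimide, O=C1CCC(=O)N1I
Why: Electrophilic iodination at the nucleophilic α-carbon of the vinylogous ester.

**Step 10**
Reactants: 16 (R)-lavandulyl iodide; 18 the iododioxinone
Product: 20 5-[(S)-2-isopropenyl-5-methylhex-4-enyl]-2,2,6-trimethyl-4H-1,3-dioxin-4-one, via lavandulylzinc iodide 19 (not isolated)
Conditions: Zn dust, LiCl, THF, 40 °C; then 18, Pd(OAc)2 (2 mol %), SPhos (4 mol %), 23 °C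
Reagents that add atoms: zinc, [Zn] (kept only in intermediate 19)
Why: Negishi coupling of a primary alkylzinc with an α-iodo enone-type partner puts the lavandulyl group on C5 under neutral conditions that spare its alkenes and its stereocentre.

**Step 11**
Reactants: 20 the lavandulyl dioxinone; 14 the prenylated lactone
Product: 22 lactol (2-hydroxy-2-dioxinonylmethyl oxane), via lithium dienolate 21 (not isolated)
Conditions: LDA, THF, −78 °C; then 14, −78 → −40 °C; AcOH
Reagents that add atoms: none
Why: γ-Deprotonation of the dioxinone gives its dienolate, whose Claisen-type addition to the lactone carbonyl should stop at the lactol alkoxide; the new hemiketal centre disappears in step 12.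

**Step 12**
Reactants: 22 the lactol
Product: 23 (Z)-alkylidene oxane tosylate
Conditions: MsCl, Et3N, CH2Cl2, 0 °C
Reagents that add atoms: none
Why: Dehydration of the hemiketal through its mesylate should give the enol ether conjugated with the dioxinone; an endocyclic isomer would give the same trienolate in step 14.

**Step 13**
Reactants: 23 the alkylidene tosylate
Product: 24 (Z)-alkylidene oxane iodide
Conditions: NaI, acetone, 56 °C
Reagents that add atoms: sodium iodide, [Na+].[I-]
Why: Finkelstein exchange provides the soft leaving group needed for C- rather than O-alkylation.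

**Step 14**
Reactants: 24 the alkylidene oxane iodide
Product: 28 tether-locked bicyclo[3.3.1]nonane cage, via lithium trienolate 25 (not isolated), via oxido-dienylketene 26 (not isolated), via dienone enolate 27 (not isolated)
Conditions: LDA (1.2 equiv), THF, −78 → 23 °C
Reagents that add atoms: none
Why: Proposed new method: LDA should remove the ε-proton at C1 to give trienolate 25, which on warming loses acetone (the dioxinone-to-ketene fragmentation) to give the oxido-dienylketene 26; thermal disrotatory 6π-electrocyclisation (C9 onto C1) closes ring A as the dearomatised dienone enolate 27, and 6-exo-tet C-alkylation of C5 by the axial CH2I arm closes ring B. The closest known reaction types are the ring closure of dienylketenes to cyclohexa-2,4-dienones (Danheiser-type benzannulation), the second C-acylation of an Effenberger cyclisation, and the enolate alkylation that closes ring B in alkylative dearomatisation–annulation routes to this family. At C1 the ketene carbon should add to the face of ring C opposite the pseudoaxial C8 methyl, which is the face that carries the axial CH2I arm; C5 can then only bond on that same face. Because C7a is tied to O2, only the adduct with C9 cis to the CH2I arm can close ring B, so the C7 side chain must end up endo and the configurations of C1 and C5 follow from C7 alone; a wrong-face adduct cannot cyclise and costs yield only. Attack at C5 rather than C3 is secured because O2 stays alkylated, which leaves C3 as the non-nucleophilic α-carbon of a vinylogous ester; C- over O-alkylation is favoured by the iodide and the lithium enolate.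

**Step 15**
Reactants: 28 the cage; 29 3-acetoxybenzoyl chloride
Product: 31 C3-(3-acetoxybenzoyl) cage, via vinyllithium 30 (not isolated)
Conditions: LiTMP (lithium 2,2,6,6-tetramethylpiperidide, commercial solution), THF, −78 °C; then 29
Reagents that add atoms: none
Why: C3 is the only acidic position of the bicyclic vinylogous ester (C1 and C5 are quaternary), so α-lithiation and acylation should install the aroyl group as on methyl-enol-ether-protected bicyclic triones.

**Step 16**
Reactants: 31 the aroylated cage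
Product: 32 C7-allyl triketone (O-acetate)
Conditions: Pd(PPh3)4 (5 mol %), HCO2H, Et3N, THF, 40 °C
Reagents that add atoms: none
Why: Tsuji–Trost hydrogenolysis: zerovalent palladium ionises the allylic C7a–O2 bond with the triketone enolate as leaving group and formate delivers hydride to the substituted terminus, which opens ring C, leaves a terminal allyl group on C7 and does not touch C7; C3 is already blocked against C-allylation.

**Step 17**
Reactants: 32 the C7-allyl triketone; 33 2-methyl-2-butene
Product: 34 target O-acetate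
Conditions: second-generation Grubbs catalyst (H2IMes)(PCy3)Cl2Ru=CHPh (5 mol %), 33 (excess), CH2Cl2, 40 °C
Reagents that add atoms: none
Why: Cross-metathesis converts the allyl into the prenyl group; the existing trisubstituted prenyl alkenes exchange degenerately and the 1,1-disubstituted isopropenyl group is a spectator.

**Step 18**
Reactants: 34 the target O-acetate
Product: 35 CNP0103487.1 (target)
Conditions: Et3N, MeOH, 23 °C
Reagents that add atoms: none
Why: Mild methanolysis of the aryl acetate frees the phenol without retro-Claisen cleavage of the triketone.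

**Compound list**

1 | 3,3-dimethylglutaric anhydride | CC1(C)CC(=O)OC(=O)C1 | starting material
2 | 5-tert-butoxy-3,3-dimethyl-5-oxopentanoic acid | CC(C)(C)OC(=O)CC(C)(C)CC(=O)O | intermediate
3 | (S)-4-benzyl-2-oxazolidinone | O=C1N[C@@H](Cc2ccccc2)CO1 | starting material
4 | mixed pivalic anhydride of 2 | CC(C)(C)OC(=O)CC(C)(C)CC(=O)OC(=O)C(C)(C)C | intermediate
5 | tert-butyl 5-[(S)-4-benzyl-2-oxooxazolidin-3-yl]-3,3-dimethyl-5-oxopentanoate | CC(C)(C)OC(=O)CC(C)(C)CC(=O)N1[C@@H](Cc2ccccc2)COC1=O | intermediate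
6 | acrolein | C=CC=O | starting material
7 | O-trimethylsilyl ether of 8 | CC(C)(C)OC(=O)CC(C)(C)[C@@H](C(=O)N1[C@@H](Cc2ccccc2)COC1=O)[C@H](O[Si](C)(C)C)C=C | intermediate
8 | tert-butyl (4R,5R)-4-[(S)-4-benzyl-2-oxooxazolidine-3-carbonyl]-5-hydroxy-3,3-dimethylhept-6-enoate (anti-aldol; C7 as in the target) | CC(C)(C)OC(=O)CC(C)(C)[C@@H](C(=O)N1[C@@H](Cc2ccccc2)COC1=O)[C@H](O)C=C | intermediate
9 | tert-butyl (4S,5R)-5-hydroxy-4-(hydroxymethyl)-3,3-dimethylhept-6-enoate | CC(C)(C)OC(=O)CC(C)(C)[C@@H](CO)[C@H](O)C=C | intermediate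
10 | tert-butyl (4S,5R)-5-hydroxy-3,3-dimethyl-4-(tosyloxymethyl)hept-6-enoate | CC(C)(C)OC(=O)CC(C)(C)[C@@H](COS(=O)(=O)c1ccc(C)cc1)[C@H](O)C=C | intermediate
11 | (5S,6R)-4,4-dimethyl-5-(tosyloxymethyl)-6-vinyltetrahydro-2H-pyran-2-one (ring C; CH2OTs and vinyl cis) | O=C1CC(C)(C)[C@@H](COS(=O)(=O)c2ccc(C)cc2)[C@@H](C=C)O1 | intermediate
12 | prenyl bromide (1-bromo-3-methylbut-2-ene) | CC(C)=CCBr | starting material
13 | lithium enolate of 11 | [Li+].[O-]C1=CC(C)(C)[C@@H](COS(=O)(=O)c2ccc(C)cc2)[C@@H](C=C)O1 | intermediate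
14 | (5S,6R)-4,4-dimethyl-3-prenyl-5-(tosyloxymethyl)-6-vinyltetrahydro-2H-pyran-2-one (both C3 epimers) | O=C1C(CC=C(C)C)C(C)(C)[C@@H](COS(=O)(=O)c2ccc(C)cc2)[C@@H](C=C)O1 | intermediate
15 | (R)-lavandulol | C=C(C)[C@H](CO)CC=C(C)C | starting material
16 | (R)-lavandulyl iodide | C=C(C)[C@H](CI)CC=C(C)C | intermediate
17 | 2,2,6-trimethyl-4H-1,3-dioxin-4-one | CC1=CC(=O)OC(C)(C)O1 | starting material
18 | 5-iodo-2,2,6-trimethyl-4H-1,3-dioxin-4-one | CC1=C(I)C(=O)OC(C)(C)O1 | intermediate
19 | (R)-lavandulylzinc iodide | C=C(C)[C@H](C[Zn]I)CC=C(C)C | intermediate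
20 | 5-[(S)-2-isopropenyl-5-methylhex-4-enyl]-2,2,6-trimethyl-4H-1,3-dioxin-4-one | CC1=C(C[C@H](CC=C(C)C)C(C)=C)C(=O)OC(C)(C)O1 | intermediate
21 | lithium dienolate of 20 | [Li+].C=C1OC(C)(C)OC([O-])=C1C[C@H](CC=C(C)C)C(C)=C | intermediate
22 | lactol: 5-lavandulyl-2,2-dimethyl-6-{[(5S,6R)-2-hydroxy-4,4-dimethyl-3-prenyl-5-(tosyloxymethyl)-6-vinyltetrahydropyran-2-yl]methyl}-1,3-dioxin-4-one (anomers) | OC1(CC2=C(C[C@H](CC=C(C)C)C(C)=C)C(=O)OC(C)(C)O2)C(CC=C(C)C)C(C)(C)[C@@H](COS(=O)(=O)c3ccc(C)cc3)[C@@H](C=C)O1 | intermediate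
23 | 6-{(Z)-[(5S,6R)-4,4-dimethyl-3-prenyl-5-(tosyloxymethyl)-6-vinyltetrahydropyran-2-ylidene]methyl}-5-lavandulyl-2,2-dimethyl-1,3-dioxin-4-one | C=C[C@H]1O/C(=C\C2=C(C[C@H](CC=C(C)C)C(C)=C)C(=O)OC(C)(C)O2)C(CC=C(C)C)C(C)(C)[C@H]1COS(=O)(=O)c3ccc(C)cc3 | intermediate
24 | iodide corresponding to 23 (CH2I in place of CH2OTs, same configuration) | C=C[C@H]1O/C(=C\C2=C(C[C@H](CC=C(C)C)C(C)=C)C(=O)OC(C)(C)O2)C(CC=C(C)C)C(C)(C)[C@H]1CI | intermediate
25 | lithium trienolate of 24 (C1 deprotonated) | [Li+].C=C[C@H]1OC(C=C2OC(C)(C)OC([O-])=C2C[C@H](CC=C(C)C)C(C)=C)=C(CC=C(C)C)C(C)(C)[C@H]1CI | intermediate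
26 | oxido-dienylketene (lithium salt; acetone lost) | [Li+].C=C[C@H]1OC(C=C([O-])C(C[C@H](CC=C(C)C)C(C)=C)=C=O)=C(CC=C(C)C)C(C)(C)[C@H]1CI | intermediate
27 | dienone enolate (lithium salt; ring A closed, C1 as in the target) | [Li+].C=C(C)[C@@H](CC=C(C)C)CC1=C([O-])C=C2O[C@H](C=C)[C@H](CI)C(C)(C)[C@]2(CC=C(C)C)C1=O | intermediate
28 | cage: bicyclo[3.3.1]nonane-4,9-dione core (C1 prenyl, C5 lavandulyl, C8 gem-dimethyl) whose C2 enol oxygen is bonded to C7a (CH-vinyl) on C7; C1, C5 and C7 as in the target | C=C(C)[C@@H](CC=C(C)C)C[C@@]12C[C@H]3[C@@H](C=C)OC(=CC1=O)[C@@](CC=C(C)C)(C2=O)C3(C)C | intermediate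
29 | 3-acetoxybenzoyl chloride | CC(=O)Oc1cccc(c1)C(Cl)=O | starting material
30 | C3-lithio derivative of 28 | C=C(C)[C@@H](CC=C(C)C)C[C@@]12C[C@H]3[C@@H](C=C)OC(=C([Li])C1=O)[C@@](CC=C(C)C)(C2=O)C3(C)C | intermediate
31 | C3-(3-acetoxybenzoyl) derivative of 28 | C=C(C)[C@@H](CC=C(C)C)C[C@@]12C[C@H]3[C@@H](C=C)OC(=C(C(=O)c4cccc(OC(C)=O)c4)C1=O)[C@@](CC=C(C)C)(C2=O)C3(C)C | intermediate
32 | target O-acetate with allyl in place of the C7 prenyl group (7-endo) | C=C(C)[C@@H](CC=C(C)C)C[C@@]12C[C@@H](CC=C)C(C)(C)[C@@](CC=C(C)C)(C(=O)C(C(=O)c3cccc(OC(C)=O)c3)=C1O)C2=O | intermediate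
33 | 2-methyl-2-butene | CC=C(C)C | starting material
34 | target O-acetate | C=C(C)[C@@H](CC=C(C)C)C[C@@]12C[C@@H](CC=C(C)C)C(C)(C)[C@@](CC=C(C)C)(C(=O)C(C(=O)c3cccc(OC(C)=O)c3)=C1O)C2=O | intermediate
35 | CNP0103487.1 | C=C(C)[C@@H](CC=C(C)C)C[C@@]12C[C@@H](CC=C(C)C)C(C)(C)[C@@](CC=C(C)C)(C(=O)C(C(=O)c3cccc(O)c3)=C1O)C2=O | target

**Totals**

Total step count: 18. Longest linear sequence: 15 steps (steps 1–7, then 11–18).

**Steps most likely to fail**

Step 14 (proposed new method). What may go wrong: the ketene carbon adds to the wrong face of ring C, the enolate alkylates on O9 instead of C5, or the ketene oligomerises before ring A closes. The fallback replaces the cascade by an Effenberger cyclisation followed by a separate enolate alkylation, both known reaction types. It sets out from 14 (with 16 for the malonyl partner) and comes back at 28. Lactone 14 is methylenated with Cp2TiMe2 (PhMe, 70 °C) to the exocyclic enol ether F1. Iodide 16 alkylates diethyl malonate (NaH, DMF) to diethyl lavandulylmalonate F2, which is saponified (KOH, EtOH/H2O) to lavandulylmalonic acid F3 and converted with (COCl)2 into lavandulylmalonyl dichloride F4. Effenberger cyclisation of F1 with F4 (KOH, BnEt3NCl, CH2Cl2, −10 → 23 °C) acylates C3 and then C1 and should give the ring A trione tosylate F5. NaI and Cs2CO3 (acetone, 50 °C) then close ring B to 28.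

Step 11. What may go wrong: the dienolate enolises 14 or fails to add to the hindered lactone carbonyl before it decomposes. The fallback uses a more reactive acyl donor; it sets out from 14 and comes back at 23. Lactone 14 is opened with MeNH(OMe)·HCl and AlMe3 to the hydroxy Weinreb amide F6, which is silylated (TESCl, imidazole) to the silyl ether F7. F7 acylates dienolate 21 to the keto-dioxinone F8. PPTS in MeOH removes the silyl group, and the hydroxy ketone cyclodehydrates (CSA, molecular sieves, PhMe) to 23.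

Step 3. What may go wrong: amine-induced polymerisation of acrolein or erosion of the anti selectivity. The fallback uses a syn-aldol and corrects C7a by inversion; it sets out from 2 and comes back at 11. Acid 2 is attached to (R)-4-benzyl-2-oxazolidinone (PivCl, Et3N, LiCl) to give the imide F9. The Evans syn-aldol (Bu2BOTf, Et3N, then 6; H2O2 work-up) should give the syn adduct F10 with C7 as required and C7a epimeric to 8. LiBH4 gives the diol F11, TsCl/pyridine the tosylate F12 and TFA the hydroxy acid F13. Mitsunobu lactonisation (PPh3, DIAD) inverts C7a and gives 11.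

**Further compounds**

F1 | step 14 | (5S,6R)-4,4-dimethyl-2-methylene-3-prenyl-5-(tosyloxymethyl)-6-vinyltetrahydropyran | C=C1O[C@H](C=C)[C@H](COS(=O)(=O)c2ccc(C)cc2)C(C)(C)C1CC=C(C)C
F2 | step 14 | diethyl 2-lavandulylmalonate | CCOC(=O)C(C[C@H](CC=C(C)C)C(C)=C)C(=O)OCC
F3 | step 14 | 2-lavandulylmalonic acid | OC(=O)C(C[C@H](CC=C(C)C)C(C)=C)C(=O)O
F4 | step 14 | 2-lavandulylmalonyl dichloride | ClC(=O)C(C[C@H](CC=C(C)C)C(C)=C)C(Cl)=O
F5 | step 14 | ring A trione tosylate (enol form; as 27 protonated, with CH2OTs) | C=C(C)[C@@H](CC=C(C)C)CC1=C(O)C=C2O[C@H](C=C)[C@H](COS(=O)(=O)c3ccc(C)cc3)C(C)(C)[C@]2(CC=C(C)C)C1=O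
F6 | step 11 | hydroxy Weinreb amide from 14 | CON(C)C(=O)C(CC=C(C)C)C(C)(C)[C@@H](COS(=O)(=O)c1ccc(C)cc1)[C@H](O)C=C
F7 | step 11 | triethylsilyl ether of F6 | CON(C)C(=O)C(CC=C(C)C)C(C)(C)[C@@H](COS(=O)(=O)c1ccc(C)cc1)[C@H](O[Si](CC)(CC)CC)C=C
F8 | step 11 | keto-dioxinone (open-chain form of 22, O-silylated) | CC1(C)OC(=O)C(C[C@H](CC=C(C)C)C(C)=C)=C(CC(=O)C(CC=C(C)C)C(C)(C)[C@@H](COS(=O)(=O)c2ccc(C)cc2)[C@H](O[Si](CC)(CC)CC)C=C)O1
F9 | step 3 | tert-butyl 5-[(R)-4-benzyl-2-oxooxazolidin-3-yl]-3,3-dimethyl-5-oxopentanoate | CC(C)(C)OC(=O)CC(C)(C)CC(=O)N1[C@H](Cc2ccccc2)COC1=O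
F10 | step 3 | syn-aldol adduct (C7 as in 8, C7a epimeric) | CC(C)(C)OC(=O)CC(C)(C)[C@@H](C(=O)N1[C@H](Cc2ccccc2)COC1=O)[C@@H](O)C=C
F11 | step 3 | C5 epimer of diol 9 | CC(C)(C)OC(=O)CC(C)(C)[C@@H](CO)[C@@H](O)C=C
F12 | step 3 | C5 epimer of tosylate 10 | CC(C)(C)OC(=O)CC(C)(C)[C@@H](COS(=O)(=O)c1ccc(C)cc1)[C@@H](O)C=C
F13 | step 3 | hydroxy acid from F12 | OC(=O)CC(C)(C)[C@@H](COS(=O)(=O)c1ccc(C)cc1)[C@@H](O)C=C
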